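**Late balance.** At late times this flask holds what its reversible cycle allows, so the end state is reckoned first and the speed of approach second.

starting material 0.010 M; partner 0.500 equiv; protic impurity 3.00 mM; free catalyst 0.06 mol%; time 15 d

    partner + free catalyst ⇌ catalyst intermediate A (K1 = 410 /M, k1 = 3.9 × 10⁵ /M/h)
    catalyst intermediate C ⇌ free catalyst + product (K2 = 0.019 M, k2 = 390 /h)
    catalyst intermediate B ⇌ catalyst intermediate C (K3 = 1.2, k3 = 6300 /h)
    starting material + catalyst intermediate A ⇌ catalyst intermediate B (K4 = 47 /M, k4 = 1.4 × 10⁶ /M/h)
    partner + protic impurity → quenched reagent (k5 = 45 /M/h)
    2 free catalyst ⇌ resting dimer, settled at all times (K6 = 3.8 × 10⁵ /M)
    free catalyst → spent catalyst (k7 = 1.4 × 10⁻⁴ /h)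

- the state of affairs at 15 d: stopped, and by what, or still going (all of the starting material has reacted / forward and back rates have come level / the partner has run out first / it is still moving / no working catalyst is left)
- the product standing at 15 d, as a percentage of the starting material charged
- amount of product if the flask were left three thousand times as long, in percent of the starting material charged

- two of one species on the left: rate k times its square, two consumed each time
- the reaction counts as stopped when no species that holds the starting material changes by six tenths of a point or more over the second half of the time
- run time (flask): 15 d

**Main cycle.** Around the catalyst, starting material and partner turn reversibly into product. Let x be the product and b the partner available, both as fractions of the starting material charged. The catalyst charge is tiny, 0.06 mol% against 0.500 equiv of partner, so its forms are left out of the balance. That balance then needs one number: the product of the cycle's equilibrium constants and the starting concentration, the charge-scaled constant κ = 4.39. It reads x = κ(1 − x)(b − x). With the full partner charge, x comes to 36.8 %.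

**Impurity added.** Protic impurity destroys partner one for one, which removes 0.300 of the charge. So b falls to 0.200, and the same balance gives x = 15.7 %. With partner steady near b − x, the last impurity decays pseudo-first-order, with a lifetime of 2.18 d. The run spans 6.88 such lifetimes.

**The rest.** Just after the start, the quench uses partner at 0.30 of the rate at which partner binds free catalyst, that binding's forward step alone, and this reckoning claims no balance during the early drain. Catalyst death has a lifetime of 298 d, much longer than the run. Neither the dimer's constant nor the death rate stands in κ. This reckoning commits, for late times, to a stop with forward and back rates level, and to the same x for the flask left standing far longer.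

**The forecast.** The forecast says: forward and back rates have come level. It gives 15.8 % at 15 d and 15.7 % for the long wait, on the ground that “product stays at equilibrium with partner”. Its first value stands slightly above the hand value.

**The result.** The simulated flask gives 15.7 % at 15.0 d and 15.7 % for the long wait, with the verdict: forward and back rates have come level. It kept 8.5 % of its partner charge beside 84.2 % of its starting material. Those readings put x/((1 − x)(b − x)) at 4.39, close to κ. The yield of this flask is a balance, not a matter of waiting.

**Second flask.** The neighbour charged with 1.20 equiv of partner has b = 0.900, and the same κ gives x = 58.2 %. Simulated, that neighbour holds 58.2 % product at 15.0 d.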